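## Structural features

The target joins three units: a guaiacyl ring (4-hydroxy-3-methoxyphenyl), a 3,4-dihydro-2H-pyran and a 6-acetyl-5-hydroxybenzofuran. The pyran runs O1–C2–C3–C4–C5=C6: C2 carries the guaiacyl ring, C3 an acetoxymethyl group, and C5 is bonded to C2′ of the benzofuran, so the C5=C6 enol ether is conjugated with the furan ring. C2 and C3 are the only stereocentres; they are adjacent, trans, and 2R,3S. Fragile points are the enol ether (acid), the O1–C2 bond (a para-hydroxybenzylic ether that can ionise toward a quinone methide under acid or base), the primary acetate, the enolisable aryl methyl ketone, and two phenols of different character, one hydrogen-bonded to the acetyl group. The real difficulty is to place oxygen on the benzylic carbon C2 in the right sense relative to C3 while the enol ether is formed, and to keep the two phenols apart. The key step uses the fact that C2 is the para-benzylic carbon of the free guaiacol: two-electron oxidation makes C2 the electrophilic end of a para-quinone methide, and the oxygen of a C6 aldehyde five atoms away closes O1–C2. A check of descriptors found no structural error: the open-chain precursor is R at the acetoxymethyl carbon, which is the same spatial arrangement as 3S in the ring (the letter changes only because C2 gains an oxygen), and the (R)-benzyl oxazolidinone is the correct enantiomer for it.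

## Logic of the disconnections

**27 ⇒ 26.** Only the O–Si bond at the benzofuran phenol is cut. The oxidation at the preceding stage must meet a single oxidisable phenol, and the gain is a last step without skeletal change. The forward step must be near neutral, so that the acetate, the enol ether and the O1–C2 ether of 27 are left alone.

**26 ⇒ 24 via 25.** The O1–C2 bond is cut, which opens the dihydropyran and removes the C2 stereocentre. The cut is made there because C2 is para-benzylic to a free guaiacol and can be reached as the electrophilic end of 25, while O1 can come from a C6 aldehyde whose enol already holds the C5=C6 double bond. The gain is an acyclic compound with one stereocentre. The forward step must oxidise only the guaiacol, close through the enol oxygen and not the carbon, and give C2 trans to C3.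

**24 ⇒ 23 ⇒ 22 ⇒ 20.** No skeletal bond is cut: the guaiacol oxygen is masked, the C6 oxidation level is lowered, and the C6–O bond is removed to leave a terminal methylene on C5. The guaiacol is carried as a methoxymethyl ether and not as a second silyl ether. An aryl silyl ether ortho to an acetyl group is the more fluoride- and base-labile of the two, so a desilylation that frees only the guaiacol could not be trusted; an acetal (acid) and a silyl ether (fluoride) are orthogonal. The gain is that 24 is unmasked one step before use and 20 is a plain 1,1-disubstituted alkene. The forward steps must put boron on the terminal carbon, oxidise without harming the acetal, and unmask the phenol without acid damage to an enolisable aldehyde.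

**20 ⇒ 11 + 19.** The sp2–sp2 bond C5–C2′ is cut. It is the natural seam between the chiral side chain and the heterocycle and gives two halves of similar size. The coupling must run under base mild enough for a 2-heteroaryl boronate, an aryl silyl ether and an acetate.

**11 ⇒ 10 ⇒ 9 ⇒ 6 + 7.** After adjusting the ester and the oxidation level at the future acetoxymethyl carbon, the C3–C4 bond is cut. 7 supplies C4, C5 and C6 with a vinyl bromide ready for coupling, and the auxiliary in 6 sets C3, the only stereocentre fixed by a reagent. The alkylation must discriminate the enolate faces and use only the allylic bromide of 7.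

**6 ⇒ 3 + 4 and 3 ⇒ 1.** The imide N–C(O) bond and the phenol O–C bond are cut, leading to commercial 1 and 4. The acetal must survive base, hydride, borane and palladium.

**19 ⇒ 18 ⇒ 17.** The C2′–B and O–Si bonds are cut. C–H borylation is chosen over metalation because the methyl ketone would not survive an organolithium. It must be selective for C2′, which the ortho substituents on the benzo ring should ensure.

**17 ⇒ 14 ⇒ 13 ⇒ 12.** The furan ring is cut at O1′–C2′ and C3′–C3a, giving the two carbons of trimethylsilylacetylene and an ortho-bromophenol; then both O–CH3 bonds and the aryl–acetyl bond are cut. The bromine of 12 marks the carbon that becomes C3a, para to the acetyl group, which fixes the regiochemistry of the annulation. The forward steps need acylation para to bromine and a coupling–cyclisation on an electron-rich bromophenol.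

## Other disconnections considered

**Alternative 1:** The cut is the C2′=C3′ double bond of the furan ring, with the aryl ester C–O bond behind it.
- Forward step: triethylamine would convert the benzylic phosphonium salt A2 into its ylide, which attacks the neighbouring ester carbonyl and expels triphenylphosphine oxide to give A1, one desilylation short of the target.
- In favour: intramolecular Wittig closure of ortho-acyloxybenzyl phosphonium salts is an established benzofuran synthesis, so on precedent this key step is better founded than the chosen one. It also avoids the heteroaryl boronate and the cross-coupling, and the endgame is the same single deprotection (equal).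
- Against: the carbonyl to be olefinated belongs to a β-alkoxyacrylate, a vinylogous carbonate of low electrophilicity. The olefination would need prolonged heating with base on a molecule that already holds the enol ether, the acetate and the ionisable benzylic ether. A2 also presupposes the finished dihydropyran with both stereocentres.
- Comparison: on structure the chosen key step does more (ring, O1–C2 and the C2 configuration, against an aromatic ring only). On mechanism Alternative 1 is the safer. On step economy it is no shorter: the acyl half of A2 needs its own stereocontrolled synthesis of about the length of the route to 24, and the phosphonium half needs a benzylic functionalisation of an acetylhydroquinone.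

**Alternative 2:** The cut removes the C3–CH2OH bond and O1–C2 at once.
- Forward step: a confined chiral Brønsted acid would activate formaldehyde for addition to the β-carbon of the E-styrene in acid A4, and the carboxyl group would capture the benzylic cation to close the δ-lactone A3.
- In favour: two bonds, the ring and both stereocentres would arise in one catalytic operation from an alkene with no stereocentre at C2 or C3. That is better stereochemical economy than a stoichiometric auxiliary followed by substrate control, and the trans relationship follows from the E geometry.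
- Against: enantioselective Prins chemistry of styrenes with formaldehyde is known where a second formaldehyde closes a dioxane; interception by an internal carboxylic acid is an extension, so in precedent it stands level with the chosen key step, not above it. The strong acid meets an electron-rich benzofuran and an enolisable ketone. A4 is racemic at its α-carbon, so the catalyst faces two diastereomeric pathways. A3 is at the lactone oxidation level, so partial reduction next to an aryl ketone, dehydration to the enol ether, acetylation and two desilylations would still be needed.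
- Comparison: on structure Alternative 2 is the more ambitious and, if it worked, the more elegant. On mechanism both plans rest on an untested capture of a benzylic electrophile by oxygen (equal). On step economy the front end is shorter but the endgame is four to five steps against one, so the totals come out close, with the chemoselective lactone reduction as an added weak point.

**Alternative 3:** The cut takes C5–C2′ and O1–C6 together.
- Forward step: Pd(PPh3)4 (zerovalent palladium) would insert into the C–I bond of iodobenzofuran A7, the aryl group would add to the central carbon of allenol A6 to give a π-allyl palladium species, and the C2 hydroxyl would attack the CH2 terminus with K2CO3 as base to give A5.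
- In favour: coupling–cyclisation of allenols with aryl halides is a known reaction type, so this key step is better precedented than the chosen one. It is also more convergent (two bonds against one) and avoids the boronate, the hydroboration and the oxidation.
- Against: A5 is the C4=C5 isomer. Moving the double bond to C5=C6 must be done selectively away from C3, since migration toward C3 would erase that stereocentre. Both stereocentres must be installed beforehand in A6 by an anti-selective addition to an aromatic aldehyde, which needs its own control element, and two silyl ethers remain to be removed.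
- Comparison: on structure Alternative 3 forms more bonds in its key step but sets no stereocentre, whereas the chosen step sets C2. On mechanism the ring closure is safer, but the uncertainty shifts to the alkene transposition. On step economy the two plans are about equal, with Alternative 3 slightly ahead up to A5 and behind after it.

Key step: step 15

Remark: the benzofuran-bearing carbon (C5 of the future pyran) is formed without control in step 12 and carried as both epimers through 22, 23 and 24; it becomes sp2 in step 15, so the mixture is of no consequence.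

## Route

Step 1
Reactants: 1 3-(4-hydroxy-3-methoxyphenyl)propanoic acid
Product: 3 3-[3-methoxy-4-(methoxymethoxy)phenyl]propanoic acid, via methoxymethyl ester 2 (not isolated)
Conditions: MOMCl (2.5 equiv), i-Pr2NEt, CH2Cl2, 0 °C to rt; then LiOH, THF/MeOH/H2O, rt; 1 M HCl to pH 4, 0 °C
Reagents that add atoms: chloromethyl methyl ether COCCl; lithium hydroxide [Li+].[OH-] (oxygen of the regenerated acid)
Why: O-alkylation of phenoxide and carboxylate by the reactive chloromethyl ether, then saponification of the labile methoxymethyl ester only; the aryl acetal is stable to base and to brief cold dilute acid.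

Step 2
Reactants: 3 3-[3-methoxy-4-(methoxymethoxy)phenyl]propanoic acid; 4 (R)-4-benzyl-2-oxazolidinone
Product: 6 (4R)-4-benzyl-3-{3-[3-methoxy-4-(methoxymethoxy)phenyl]propanoyl}-1,3-oxazolidin-2-one, via mixed pivalic anhydride 5 (not isolated)
Conditions: PivCl, Et3N, THF, −20 °C; then 4, LiCl, −20 °C to rt
Reagents that add atoms: none
Why: N-acylation of the oxazolidinone through a mixed anhydride; LiCl and Et3N make the carbamate nitrogen nucleophilic enough without butyllithium, and attack occurs at the less hindered acyl carbon.

Step 3
Reactants: 6 (4R)-4-benzyl-3-{3-[3-methoxy-4-(methoxymethoxy)phenyl]propanoyl}-1,3-oxazolidin-2-one; 7 2,3-dibromopropene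
Product: 9 (4R)-4-benzyl-3-[(2S)-4-bromo-2-{[3-methoxy-4-(methoxymethoxy)phenyl]methyl}pent-4-enoyl]-1,3-oxazolidin-2-one, via sodium enolate 8 (not isolated)
Conditions: NaHMDS (1.1 equiv), THF, −78 °C; then 7 (3 equiv), −78 to −40 °C
Reagents that add atoms: none
Why: Evans asymmetric alkylation: the chelated Z-enolate is shielded on one face by the benzyl group of the auxiliary, so the allylic bromide (the vinylic bromide is inert to SN2) enters from the open face and sets the S centre that becomes C3 of the target.

Step 4
Reactants: 9 (4R)-4-benzyl-3-[(2S)-4-bromo-2-{[3-methoxy-4-(methoxymethoxy)phenyl]methyl}pent-4-enoyl]-1,3-oxazolidin-2-one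
Product: 10 (2S)-4-bromo-2-{[3-methoxy-4-(methoxymethoxy)phenyl]methyl}pent-4-en-1-ol
Conditions: LiBH4 (2 equiv), MeOH (1 equiv), THF, 0 °C
Reagents that add atoms: none
Why: Reductive cleavage of the imide by hydride attack at the exocyclic carbonyl gives the primary alcohol without epimerisation and releases the auxiliary for recovery; the vinyl bromide and the acetal are inert.

Step 5
Reactants: 10 (2S)-4-bromo-2-{[3-methoxy-4-(methoxymethoxy)phenyl]methyl}pent-4-en-1-ol
Product: 11 (2S)-4-bromo-2-{[3-methoxy-4-(methoxymethoxy)phenyl]methyl}pent-4-en-1-yl acetate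
Conditions: Ac2O, pyridine, DMAP (cat.), CH2Cl2, rt
Reagents that add atoms: acetic anhydride CC(=O)OC(C)=O
Why: DMAP-catalysed acylation of the primary alcohol installs the acetate of the target early, where it also serves as the protecting group.

Step 6
Reactants: 12 2-bromo-1,4-dimethoxybenzene
Product: 13 1-(4-bromo-2,5-dimethoxyphenyl)ethanone
Conditions: AcCl, AlCl3, CH2Cl2, 0 °C to rt
Reagents that add atoms: acetyl chloride CC(Cl)=O
Why: Friedel–Crafts acylation at the position para to bromine and ortho to a methoxy group, the least hindered activated site; partial loss of the methyl group next to the new ketone would be harmless because step 7 removes both.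

Step 7
Reactants: 13 1-(4-bromo-2,5-dimethoxyphenyl)ethanone
Product: 14 1-(4-bromo-2,5-dihydroxyphenyl)ethanone
Conditions: BBr3 (3 equiv), CH2Cl2, −78 °C to rt; H2O
Reagents that add atoms: none
Why: Lewis-acid cleavage of both aryl methyl ethers; the acetyl group makes the resulting hydroquinone less prone to air oxidation than the parent.

Step 8
Reactants: 14 1-(4-bromo-2,5-dihydroxyphenyl)ethanone
Product: 17 1-(5-hydroxy-1-benzofuran-6-yl)ethanone, via silylalkyne 15 (not isolated), via ethynylphenol 16 (not isolated)
Conditions: trimethylsilylacetylene, Pd(PPh3)2Cl2 (3 mol %), CuI (6 mol %), Et3N, DMF, 60 °C, argon, sealed; then TBAF, THF, 60 °C; aq. NH4Cl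
Reagents that add atoms: trimethylsilylacetylene C#C[Si](C)(C)C
Why: Sonogashira coupling at the bromide (activated by the para acetyl group), then fluoride removes the silyl group and the phenoxide next to the alkyne adds 5-endo-dig to the acetyl-polarised triple bond (benzofuran annulation). Only the hydroxyl ortho to the alkyne can cyclise, so the 6-acetyl-5-hydroxy pattern follows from the position of the bromine.

Step 9
Reactants: 17 1-(5-hydroxy-1-benzofuran-6-yl)ethanone
Product: 18 1-{5-[(triisopropylsilyl)oxy]-1-benzofuran-6-yl}ethanone
Conditions: TIPSCl, imidazole, DMAP (cat.), DMF, 40 °C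
Reagents that add atoms: chlorotriisopropylsilane CC(C)[Si](Cl)(C(C)C)C(C)C
Why: Silylation of the hydrogen-bonded phenol; the bulky silyl group is chosen to survive aqueous phosphate and borane, and imidazole avoids enol silane formation at the methyl ketone.

Step 10
Reactants: 18 1-{5-[(triisopropylsilyl)oxy]-1-benzofuran-6-yl}ethanone
Product: 19 1-{2-(4,4,5,5-tetramethyl-1,3,2-dioxaborolan-2-yl)-5-[(triisopropylsilyl)oxy]-1-benzofuran-6-yl}ethanone
Conditions: [Ir(OMe)(cod)]2 (1.5 mol %), 4,4′-di-tert-butyl-2,2′-bipyridine (3 mol %), B2pin2 (1.0 equiv), THF, 50 °C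
Reagents that add atoms: bis(pinacolato)diboron CC1(C)OB(OC1(C)C)B1OC(C)(C)C(C)(C)O1
Why: Iridium-catalysed C–H borylation; the C2′–H next to the furan oxygen is the most reactive C–H bond of a benzofuran and the benzo C–H bonds are blocked by ortho substituents, while the ketone, which rules out lithiation, is tolerated.

Step 11
Reactants: 11 (2S)-4-bromo-2-{[3-methoxy-4-(methoxymethoxy)phenyl]methyl}pent-4-en-1-yl acetate; 19 1-{2-(4,4,5,5-tetramethyl-1,3,2-dioxaborolan-2-yl)-5-[(triisopropylsilyl)oxy]-1-benzofuran-6-yl}ethanone
Product: 20 (2S)-4-{6-acetyl-5-[(triisopropylsilyl)oxy]-1-benzofuran-2-yl}-2-{[3-methoxy-4-(methoxymethoxy)phenyl]methyl}pent-4-en-1-yl acetate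
Conditions: 19 (1.3 equiv), Pd(dppf)Cl2 (5 mol %), K3PO4 (3 equiv, aq.), THF, 40 °C
Reagents that add atoms: none
Why: Suzuki–Miyaura coupling of the alkenyl bromide with the 2-benzofuranyl boronate forms C5–C2′; mild aqueous phosphate at 40 °C limits protodeboronation and spares the acetate and the aryl silyl ether, and the stereocentre is not involved.

Step 12
Reactants: 20 (2S)-4-{6-acetyl-5-[(triisopropylsilyl)oxy]-1-benzofuran-2-yl}-2-{[3-methoxy-4-(methoxymethoxy)phenyl]methyl}pent-4-en-1-yl acetate
Product: 22 (2R)-4-{6-acetyl-5-[(triisopropylsilyl)oxy]-1-benzofuran-2-yl}-5-hydroxy-2-{[3-methoxy-4-(methoxymethoxy)phenyl]methyl}pentyl acetate (both C4 epimers), via alkylborane 21 (not isolated)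
Conditions: 9-BBN (2.5 equiv), THF, 0 °C to rt; then NaBO3·4H2O, THF/H2O, rt
Reagents that add atoms: sodium perborate [Na+].[O-]OB=O (the hydroxyl oxygen)
Why: Anti-Markovnikov hydroboration places boron on the terminal carbon of the 1,1-disubstituted alkene and perborate oxidises the C–B bond under conditions mild enough for the acetate and the aryl silyl ether. The new centre is not controlled and need not be, and any acetyl group reduced by the borane is returned to the ketone in step 13.

Step 13
Reactants: 22 (2R)-4-{6-acetyl-5-[(triisopropylsilyl)oxy]-1-benzofuran-2-yl}-5-hydroxy-2-{[3-methoxy-4-(methoxymethoxy)phenyl]methyl}pentyl acetate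
Product: 23 (2R)-4-{6-acetyl-5-[(triisopropylsilyl)oxy]-1-benzofuran-2-yl}-2-{[3-methoxy-4-(methoxymethoxy)phenyl]methyl}-5-oxopentyl acetate (both C4 epimers)
Conditions: Dess–Martin periodinane (2.5 equiv), NaHCO3, CH2Cl2, 0 °C to rt
Reagents that add atoms: none
Why: Dess–Martin oxidation of the primary alcohol to the aldehyde, buffered to protect the acetal; the excess also reoxidises any 1-hydroxyethyl group from step 12, and the enolisable α-aryl aldehyde is used without storage.

Step 14
Reactants: 23 (2R)-4-{6-acetyl-5-[(triisopropylsilyl)oxy]-1-benzofuran-2-yl}-2-{[3-methoxy-4-(methoxymethoxy)phenyl]methyl}-5-oxopentyl acetate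
Product: 24 (2R)-4-{6-acetyl-5-[(triisopropylsilyl)oxy]-1-benzofuran-2-yl}-2-[(4-hydroxy-3-methoxyphenyl)methyl]-5-oxopentyl acetate (both C4 epimers)
Conditions: NaHSO4·SiO2, CH2Cl2, rt
Reagents that add atoms: none
Why: Acid-catalysed acetal cleavage: a phenolic methoxymethyl ether ionises readily because the phenol is a good leaving group, so a solid acid at room temperature should suffice, and the aryl silyl ether, acetate, ketone and aldehyde are inert to it. This acid/fluoride pairing replaces an unreliable selective desilylation between two aryl silyl ethers.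

Step 15
Reactants: 24 (2R)-4-{6-acetyl-5-[(triisopropylsilyl)oxy]-1-benzofuran-2-yl}-2-[(4-hydroxy-3-methoxyphenyl)methyl]-5-oxopentyl acetate
Product: 26 [(2R,3S)-5-{6-acetyl-5-[(triisopropylsilyl)oxy]-1-benzofuran-2-yl}-2-(4-hydroxy-3-methoxyphenyl)-3,4-dihydro-2H-pyran-3-yl]methyl acetate, via quinone methide 25 (not isolated)
Conditions: Ag2O (1.5 equiv), 4 Å molecular sieves, CH2Cl2 (0.01 M), rt, dark
Reagents that add atoms: none
Why: Proposed new method: Ag2O should remove two electrons and two protons from the free guaiacol of 24 to give the para-quinone methide 25, whose exocyclic carbon (the future C2) is a strong electrophile; the aldehyde oxygen, reacting as its benzofuran-stabilised enol or as the carbonyl followed by loss of the acidic C5 proton, should add to it in a 1,6-fashion that restores the phenol, the closest known reaction type being intramolecular capture of Ag2O- or DDQ-generated para-quinone methides of 4-alkylguaiacols by hydroxyl or carboxyl oxygen. The single ring closes in the 6-exo-trig mode, O1 attacking the exocyclic methide carbon, while attack through the enol carbon would need a four-membered ring and is excluded. The new stereocentre C2 is controlled by the existing C3 centre: in a chair-like arrangement the quinone methide residue and the acetoxymethyl group both lie pseudo-equatorial, which leads to the 2R,3S trans product, and because the para-hydroxybenzylic ether can reopen to 25 on the basic oxide surface, any cis isomer should drain into the more stable trans one. The step needs chemoselective oxidation, secured by the benzofuran phenol being silylated so that only one oxidisable phenol is present, and it needs ring closure to outrun dimerisation and tautomerisation to the styrene, for which high dilution, an anhydrous non-nucleophilic solvent and the five-atom tether are relied on. The oxidant is kept near stoichiometric because the product is again a 4-alkylguaiacol.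

Step 16
Reactants: 26 [(2R,3S)-5-{6-acetyl-5-[(triisopropylsilyl)oxy]-1-benzofuran-2-yl}-2-(4-hydroxy-3-methoxyphenyl)-3,4-dihydro-2H-pyran-3-yl]methyl acetate
Product: 27 propolis-benzofuran A
Conditions: TBAF (1.1 equiv), AcOH (1.2 equiv), THF, 0 °C
Reagents that add atoms: none
Why: Fluoride-induced Si–O cleavage; the aryl silyl ether next to the acetyl group is especially labile, and buffering with AcOH keeps the medium near neutral so that the acetate, the enol ether and the base-sensitive O1–C2 ether are not disturbed.

## Compound list

1 | 3-(4-hydroxy-3-methoxyphenyl)propanoic acid | COc1cc(CCC(=O)O)ccc1O | starting material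
2 | methoxymethyl 3-[3-methoxy-4-(methoxymethoxy)phenyl]propanoate (not isolated) | COCOC(=O)CCc1ccc(OCOC)c(OC)c1 | intermediate
3 | 3-[3-methoxy-4-(methoxymethoxy)phenyl]propanoic acid | COCOc1ccc(CCC(=O)O)cc1OC | intermediate
4 | (R)-4-benzyl-2-oxazolidinone | O=C1N[C@H](Cc2ccccc2)CO1 | starting material
5 | 3-[3-methoxy-4-(methoxymethoxy)phenyl]propanoic pivalic anhydride (not isolated) | COCOc1ccc(CCC(=O)OC(=O)C(C)(C)C)cc1OC | intermediate
6 | (4R)-4-benzyl-3-{3-[3-methoxy-4-(methoxymethoxy)phenyl]propanoyl}-1,3-oxazolidin-2-one | COCOc1ccc(CCC(=O)N2[C@H](Cc3ccccc3)COC2=O)cc1OC | intermediate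
7 | 2,3-dibromopropene | C=C(Br)CBr | starting material
8 | sodium (Z)-enolate of 6 (not isolated) | COCOc1ccc(C/C=C(\[O-])N2[C@H](Cc3ccccc3)COC2=O)cc1OC.[Na+] | intermediate
9 | (4R)-4-benzyl-3-[(2S)-4-bromo-2-{[3-methoxy-4-(methoxymethoxy)phenyl]methyl}pent-4-enoyl]-1,3-oxazolidin-2-one | COCOc1ccc(C[C@@H](CC(Br)=C)C(=O)N2[C@H](Cc3ccccc3)COC2=O)cc1OC | intermediate
10 | (2S)-4-bromo-2-{[3-methoxy-4-(methoxymethoxy)phenyl]methyl}pent-4-en-1-ol | COCOc1ccc(C[C@@H](CC(Br)=C)CO)cc1OC | intermediate
11 | (2S)-4-bromo-2-{[3-methoxy-4-(methoxymethoxy)phenyl]methyl}pent-4-en-1-yl acetate | COCOc1ccc(C[C@@H](CC(Br)=C)COC(C)=O)cc1OC | intermediate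
12 | 2-bromo-1,4-dimethoxybenzene | COc1ccc(OC)c(Br)c1 | starting material
13 | 1-(4-bromo-2,5-dimethoxyphenyl)ethanone | CC(=O)c1cc(OC)c(Br)cc1OC | intermediate
14 | 1-(4-bromo-2,5-dihydroxyphenyl)ethanone | CC(=O)c1cc(O)c(Br)cc1O | intermediate
15 | 1-{2,5-dihydroxy-4-[(trimethylsilyl)ethynyl]phenyl}ethanone (not isolated) | CC(=O)c1cc(O)c(C#C[Si](C)(C)C)cc1O | intermediate
16 | 1-(4-ethynyl-2,5-dihydroxyphenyl)ethanone (not isolated) | CC(=O)c1cc(O)c(C#C)cc1O | intermediate
17 | 1-(5-hydroxy-1-benzofuran-6-yl)ethanone | CC(=O)c1cc2occc2cc1O | intermediate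
18 | 1-{5-[(triisopropylsilyl)oxy]-1-benzofuran-6-yl}ethanone | CC(=O)c1cc2occc2cc1O[Si](C(C)C)(C(C)C)C(C)C | intermediate
19 | 1-{2-(4,4,5,5-tetramethyl-1,3,2-dioxaborolan-2-yl)-5-[(triisopropylsilyl)oxy]-1-benzofuran-6-yl}ethanone | CC(=O)c1cc2oc(B3OC(C)(C)C(C)(C)O3)cc2cc1O[Si](C(C)C)(C(C)C)C(C)C | intermediate
20 | (2S)-4-{6-acetyl-5-[(triisopropylsilyl)oxy]-1-benzofuran-2-yl}-2-{[3-methoxy-4-(methoxymethoxy)phenyl]methyl}pent-4-en-1-yl acetate | COCOc1ccc(C[C@@H](CC(=C)c2cc3cc(O[Si](C(C)C)(C(C)C)C(C)C)c(C(C)=O)cc3o2)COC(C)=O)cc1OC | intermediate
21 | B-alkyl-9-borabicyclo[3.3.1]nonane from 20, boron on the terminal carbon (not isolated; both epimers at the benzofuran-bearing carbon) | COCOc1ccc(C[C@@H](CC(CB2C3CCCC2CCC3)c2cc3cc(O[Si](C(C)C)(C(C)C)C(C)C)c(C(C)=O)cc3o2)COC(C)=O)cc1OC | intermediate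
22 | (2R)-4-{6-acetyl-5-[(triisopropylsilyl)oxy]-1-benzofuran-2-yl}-5-hydroxy-2-{[3-methoxy-4-(methoxymethoxy)phenyl]methyl}pentyl acetate (both C4 epimers) | COCOc1ccc(C[C@@H](CC(CO)c2cc3cc(O[Si](C(C)C)(C(C)C)C(C)C)c(C(C)=O)cc3o2)COC(C)=O)cc1OC | intermediate
23 | (2R)-4-{6-acetyl-5-[(triisopropylsilyl)oxy]-1-benzofuran-2-yl}-2-{[3-methoxy-4-(methoxymethoxy)phenyl]methyl}-5-oxopentyl acetate (both C4 epimers) | COCOc1ccc(C[C@@H](CC(C=O)c2cc3cc(O[Si](C(C)C)(C(C)C)C(C)C)c(C(C)=O)cc3o2)COC(C)=O)cc1OC | intermediate
24 | (2R)-4-{6-acetyl-5-[(triisopropylsilyl)oxy]-1-benzofuran-2-yl}-2-[(4-hydroxy-3-methoxyphenyl)methyl]-5-oxopentyl acetate (both C4 epimers) | COc1cc(C[C@H](COC(C)=O)CC(C=O)c2cc3cc(O[Si](C(C)C)(C(C)C)C(C)C)c(C(C)=O)cc3o2)ccc1O | intermediate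
25 | para-quinone methide of 24 (not isolated) | COC1=CC(=C[C@H](COC(C)=O)CC(C=O)c2cc3cc(O[Si](C(C)C)(C(C)C)C(C)C)c(C(C)=O)cc3o2)C=CC1=O | intermediate
26 | [(2R,3S)-5-{6-acetyl-5-[(triisopropylsilyl)oxy]-1-benzofuran-2-yl}-2-(4-hydroxy-3-methoxyphenyl)-3,4-dihydro-2H-pyran-3-yl]methyl acetate | COc1cc([C@@H]2OC=C(c3cc4cc(O[Si](C(C)C)(C(C)C)C(C)C)c(C(C)=O)cc4o3)C[C@H]2COC(C)=O)ccc1O | intermediate
27 | propolis-benzofuran A, [(2R,3S)-5-(6-acetyl-5-hydroxy-1-benzofuran-2-yl)-2-(4-hydroxy-3-methoxyphenyl)-3,4-dihydro-2H-pyran-3-yl]methyl acetate | COc1cc([C@@H]2OC=C(c3cc4cc(O)c(C(C)=O)cc4o3)C[C@H]2COC(C)=O)ccc1O | target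

## Step count and least certain steps

Total: 16 steps. Longest linear sequence: 11 steps (from 1 through steps 1–5 and 11–16; the branch from 12 through steps 6–10 and 11–16 is equally long).

**Step 15 (key step, new reaction type).**
- What may go wrong: ring closure by the weakly nucleophilic aldehyde or enol oxygen may be slower than tautomerisation of the quinone methide to the styrene (which erases C3) or than intermolecular coupling. A second benzylic oxidation of the product, or oxidation of the enolisable aldehyde on the silver surface, may also compete.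
- Fallback (known reaction types): setting out from 24, the oxidation is run with Ag2O in acetone–water, so that water, an established trap for such quinone methides, takes the benzylic carbon. The resulting para-hydroxybenzylic alcohol closes onto the aldehyde and is taken on as the 6-hydroxytetrahydropyran lactol F1. Acid-catalysed dehydration of the lactol (PPTS, toluene, 4 Å molecular sieves, 60 °C), under which the benzylic C2–O bond can ionise and settle trans, returns to the route at 26.

**Step 8.**
- What may go wrong: oxidation of the hydroquinone to the quinone in the basic copper-containing medium, slow oxidative addition into a bromide that carries an ortho phenoxide, or incomplete ring closure.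
- Fallback: setting out from 14, both phenols are acetylated (Ac2O, pyridine) to 1-(2,5-diacetoxy-4-bromophenyl)ethanone F2. Sonogashira coupling with trimethylsilylacetylene then gives the silylalkyne diacetate F3. K2CO3 in MeOH at 60 °C removes the acetyl and silyl groups and lets the freed phenoxide add to the acetyl-activated alkyne, returning at 17.

**Step 11.**
- What may go wrong: protodeboronation of the 2-benzofuranyl boronate faster than transmetalation, or base-induced loss of the aryl silyl ether or the acetate.
- Fallback without boron: setting out from 11, Sonogashira coupling with trimethylsilylacetylene (Pd(PPh3)2Cl2, CuI, Et3N) gives the silyl enyne F4, and TBAF/AcOH gives the terminal enyne F5. F5 and 14 under the coupling–cyclisation conditions of step 8 give the benzofuranol F6, and silylation (TIPSCl, imidazole) returns at 20.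

**Step 14.**
- What may go wrong: acid-promoted self-condensation of the enolisable α-aryl aldehyde, or capture of the liberated formaldehyde by its enol or by the electron-rich ring, during unmasking.
- Fallback: setting out from 22, the acetal is removed before the aldehyde exists (same solid acid) to give the phenol alcohol F7. Both hydroxyls are silylated (TESCl, imidazole) to the bis(triethylsilyl) ether F8. Swern oxidation, which converts a primary triethylsilyl ether directly into the aldehyde and leaves aryl silyl ethers alone, gives the aryl triethylsilyl ether aldehyde F9. Aqueous citric acid in THF removes the labile aryl triethylsilyl group while the triisopropylsilyl ether stays, returning at 24.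

## Further compounds

F1 | step 15 | [(3S)-5-{6-acetyl-5-[(triisopropylsilyl)oxy]-1-benzofuran-2-yl}-6-hydroxy-2-(4-hydroxy-3-methoxyphenyl)tetrahydro-2H-pyran-3-yl]methyl acetate (lactol, mixture at C2, C5 and C6) | COc1cc(C2OC(O)C(c3cc4cc(O[Si](C(C)C)(C(C)C)C(C)C)c(C(C)=O)cc4o3)C[C@H]2COC(C)=O)ccc1O
F2 | step 8 | 1-(2,5-diacetoxy-4-bromophenyl)ethanone | CC(=O)Oc1cc(C(C)=O)c(OC(C)=O)cc1Br
F3 | step 8 | 1-{2,5-diacetoxy-4-[(trimethylsilyl)ethynyl]phenyl}ethanone | CC(=O)Oc1cc(C(C)=O)c(OC(C)=O)cc1C#C[Si](C)(C)C
F4 | step 11 | (2S)-2-{[3-methoxy-4-(methoxymethoxy)phenyl]methyl}-4-methylidene-6-(trimethylsilyl)hex-5-yn-1-yl acetate | COCOc1ccc(C[C@@H](CC(=C)C#C[Si](C)(C)C)COC(C)=O)cc1OC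
F5 | step 11 | (2S)-2-{[3-methoxy-4-(methoxymethoxy)phenyl]methyl}-4-methylidenehex-5-yn-1-yl acetate | COCOc1ccc(C[C@@H](CC(=C)C#C)COC(C)=O)cc1OC
F6 | step 11 | (2S)-4-(6-acetyl-5-hydroxy-1-benzofuran-2-yl)-2-{[3-methoxy-4-(methoxymethoxy)phenyl]methyl}pent-4-en-1-yl acetate | COCOc1ccc(C[C@@H](CC(=C)c2cc3cc(O)c(C(C)=O)cc3o2)COC(C)=O)cc1OC
F7 | step 14 | (2R)-4-{6-acetyl-5-[(triisopropylsilyl)oxy]-1-benzofuran-2-yl}-5-hydroxy-2-[(4-hydroxy-3-methoxyphenyl)methyl]pentyl acetate | COc1cc(C[C@H](COC(C)=O)CC(CO)c2cc3cc(O[Si](C(C)C)(C(C)C)C(C)C)c(C(C)=O)cc3o2)ccc1O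
F8 | step 14 | (2R)-4-{6-acetyl-5-[(triisopropylsilyl)oxy]-1-benzofuran-2-yl}-2-({3-methoxy-4-[(triethylsilyl)oxy]phenyl}methyl)-5-[(triethylsilyl)oxy]pentyl acetate | COc1cc(C[C@H](COC(C)=O)CC(CO[Si](CC)(CC)CC)c2cc3cc(O[Si](C(C)C)(C(C)C)C(C)C)c(C(C)=O)cc3o2)ccc1O[Si](CC)(CC)CC
F9 | step 14 | (2R)-4-{6-acetyl-5-[(triisopropylsilyl)oxy]-1-benzofuran-2-yl}-2-({3-methoxy-4-[(triethylsilyl)oxy]phenyl}methyl)-5-oxopentyl acetate | COc1cc(C[C@H](COC(C)=O)CC(C=O)c2cc3cc(O[Si](C(C)C)(C(C)C)C(C)C)c(C(C)=O)cc3o2)ccc1O[Si](CC)(CC)CC
A1 | alternative 1 | [(2R,3S)-5-(6-acetyl-5-hydroxy-1-benzofuran-2-yl)-2-{4-[(tert-butyldimethylsilyl)oxy]-3-methoxyphenyl}-3,4-dihydro-2H-pyran-3-yl]methyl acetate | COc1cc([C@@H]2OC=C(c3cc4cc(O)c(C(C)=O)cc4o3)C[C@H]2COC(C)=O)ccc1O[Si](C)(C)C(C)(C)C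
A2 | alternative 1 | {[4-acetyl-5-hydroxy-2-({(2R,3S)-3-(acetoxymethyl)-2-{4-[(tert-butyldimethylsilyl)oxy]-3-methoxyphenyl}-3,4-dihydro-2H-pyran-5-carbonyl}oxy)phenyl]methyl}triphenylphosphonium bromide | COc1cc([C@@H]2OC=C(C(=O)Oc3cc(C(C)=O)c(O)cc3C[P+](c3ccccc3)(c3ccccc3)c3ccccc3)C[C@H]2COC(C)=O)ccc1O[Si](C)(C)C(C)(C)C.[Br-]
A3 | alternative 2 | (5S,6R)-3-{6-acetyl-5-[(tert-butyldimethylsilyl)oxy]-1-benzofuran-2-yl}-6-{4-[(tert-butyldimethylsilyl)oxy]-3-methoxyphenyl}-5-(hydroxymethyl)tetrahydro-2H-pyran-2-one (both C3 epimers) | COc1cc([C@@H]2OC(=O)C(c3cc4cc(O[Si](C)(C)C(C)(C)C)c(C(C)=O)cc4o3)C[C@H]2CO)ccc1O[Si](C)(C)C(C)(C)C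
A4 | alternative 2 | (E)-2-{6-acetyl-5-[(tert-butyldimethylsilyl)oxy]-1-benzofuran-2-yl}-5-{4-[(tert-butyldimethylsilyl)oxy]-3-methoxyphenyl}pent-4-enoic acid (racemic) | COc1cc(/C=C/CC(C(=O)O)c2cc3cc(O[Si](C)(C)C(C)(C)C)c(C(C)=O)cc3o2)ccc1O[Si](C)(C)C(C)(C)C
A5 | alternative 3 | [(2R,3S)-5-{6-acetyl-5-[(tert-butyldimethylsilyl)oxy]-1-benzofuran-2-yl}-2-{4-[(tert-butyldimethylsilyl)oxy]-3-methoxyphenyl}-3,6-dihydro-2H-pyran-3-yl]methyl acetate | COc1cc([C@@H]2OCC(c3cc4cc(O[Si](C)(C)C(C)(C)C)c(C(C)=O)cc4o3)=C[C@H]2COC(C)=O)ccc1O[Si](C)(C)C(C)(C)C
A6 | alternative 3 | (2S)-2-[(R)-{4-[(tert-butyldimethylsilyl)oxy]-3-methoxyphenyl}(hydroxy)methyl]penta-3,4-dien-1-yl acetate | COc1cc([C@H](O)[C@H](COC(C)=O)C=C=C)ccc1O[Si](C)(C)C(C)(C)C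
A7 | alternative 3 | 1-{5-[(tert-butyldimethylsilyl)oxy]-2-iodo-1-benzofuran-6-yl}ethanone | CC(=O)c1cc2oc(I)cc2cc1O[Si](C)(C)C(C)(C)C
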